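The target is disconnected at C10–C11 and at the C9–CH3 bond (carotenoid numbering). The key step exploits the enyne segment C7≡C8–C9(CH3)=C10H on C6 of the trimethylcyclohexene ring: it is a methyl group and C11 placed on the same side of the outer triple bond of a ring-bound buta-1,3-diyne. One operation, zirconium-catalysed methylalumination and palladium/zinc cross-coupling in the same flask, installs the C9 methyl, fixes the 9E geometry kinetically and joins the C13 ring diyne to the C16 chain. The precursor is the (3R)-silyloxy ring diyne with a free terminal alkyne; its partner is an all-E C16 iodohexaene carrying the C8' oxygen as a silyl ether.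

Key step: step 12

Remark on numbering: carotenoid numbering is used for the target skeleton (ring C1 = CMe2, C3 = carbinol, C5 = methyl-bearing, C6 = alkynyl-bearing; chain C7 to C15, then C15' to the aldehyde carbon C8').
Assumption: the two reductases of step 1 are used as recombinant cell or lysate preparations with glucose/glucose dehydrogenase cofactor recycling; baker's yeast can stand in for the ene-reductase.
Remark on a name: the C16 partner 18 has six conjugated C=C bonds, the iodoalkene included, and is therefore named as a hexaene.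

Step 1
Reactants: 1 ketoisophorone (2,6,6-trimethylcyclohex-2-ene-1,4-dione)
Product: 3 (4R,6R)-4-hydroxy-2,2,6-trimethylcyclohexan-1-one (actinol), via (6R)-levodione 2 (not isolated)
Conditions: OYE2 (old yellow enzyme of Saccharomyces cerevisiae), NADP+/NAD+ (cat.), glucose dehydrogenase, D-glucose, phosphate buffer pH 7, 30 °C; then levodione reductase (Corynebacterium aquaticum), same pot, 30 °C; crystallisation
Reagents that add atoms: none
Why: The ene-reductase saturates the enedione C=C to give (6R)-2 and the ketoreductase then delivers hydride to one face of the unhindered C4 carbonyl only, so the enzyme sets the (4R) carbinol that becomes C3 of the target while the flanked C1 ketone is untouched (biocatalytic ene-reduction followed by ketone reduction).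

Step 2
Reactants: 3 (4R,6R)-4-hydroxy-2,2,6-trimethylcyclohexan-1-one
Product: 4 (4R,6R)-4-[(tert-butyldimethylsilyl)oxy]-2,2,6-trimethylcyclohexan-1-one
Conditions: TBSCl, imidazole, DMF, 23 °C
Reagents that add atoms: tert-butyldimethylsilyl chloride, CC(C)(C)[Si](C)(C)Cl
Why: Imidazole-promoted silylation of an unhindered secondary alcohol is routine, and the silyloxy group sits γ to the ketone, so neither elimination nor epimerisation of the carbinol centre is possible.

Step 3
Reactants: 4 (4R,6R)-4-[(tert-butyldimethylsilyl)oxy]-2,2,6-trimethylcyclohexan-1-one; 5 1,4-bis(trimethylsilyl)buta-1,3-diyne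
Product: 7 (4R,6R)-4-[(tert-butyldimethylsilyl)oxy]-2,2,6-trimethyl-1-[4-(trimethylsilyl)buta-1,3-diyn-1-yl]cyclohexan-1-ol (mixture of C1 epimers), via lithium diynide 6 (not isolated)
Conditions: 5, MeLi·LiBr, THF, −78 → 23 °C; then 4, THF, −78 → 0 °C; H2O quench
Reagents that add atoms: none
Why: Desilylative monolithiation of 5 gives the rod-shaped, unhindered diynyllithium 6, which adds 1,2 to the hindered ketone (acetylide addition) faster than it enolises it; the new carbinol centre forms as an epimer mixture that step 4 erases.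

Step 4
Reactants: 7 (4R,6R)-4-[(tert-butyldimethylsilyl)oxy]-2,2,6-trimethyl-1-[4-(trimethylsilyl)buta-1,3-diyn-1-yl]cyclohexan-1-ol
Product: 8 tert-butyldimethyl{[(1R)-3,5,5-trimethyl-4-[4-(trimethylsilyl)buta-1,3-diyn-1-yl]cyclohex-3-en-1-yl]oxy}silane
Conditions: POCl3, pyridine, 90 °C
Reagents that add atoms: none
Why: Dehydration through the dichlorophosphate (POCl3/pyridine elimination) can only remove the methine hydrogen at the methyl-bearing carbon because the other neighbour is quaternary, so both carbinol epimers converge on the tetrasubstituted C5=C6 alkene conjugated to the diyne.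

Step 5
Reactants: 8 tert-butyldimethyl{[(1R)-3,5,5-trimethyl-4-[4-(trimethylsilyl)buta-1,3-diyn-1-yl]cyclohex-3-en-1-yl]oxy}silane
Product: 9 {[(1R)-4-(buta-1,3-diyn-1-yl)-3,5,5-trimethylcyclohex-3-en-1-yl]oxy}(tert-butyl)dimethylsilane (ring diyne, (3R) in carotenoid numbering)
Conditions: K2CO3 (cat.), MeOH–THF, 0 °C; used at once as a cold solution, dark
Reagents that add atoms: none
Why: Base-catalysed methanolysis cleaves only the alkynyl C–Si bond (protodesilylation) and leaves the secondary silyl ether; the terminal diyne is not stored, to avoid oligomerisation.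

Step 6
Reactants: 10 ethyl tiglate (ethyl (2E)-2-methylbut-2-enoate)
Product: 11 ethyl (2E)-4-bromo-2-methylbut-2-enoate
Conditions: NBS, AIBN (cat.), PhCF3 (or CCl4), reflux; fractional distillation
Reagents that add atoms: N-bromosuccinimide, O=C1CCC(=O)N1Br
Why: Wohl–Ziegler bromination through the delocalised allyl radical places bromine on the γ-methyl group, and the (E)-γ-bromide is separated from the bromomethyl regioisomer by distillation.

Step 7
Reactants: 11 ethyl (2E)-4-bromo-2-methylbut-2-enoate
Product: 12 ethyl (2E)-4-(diethoxyphosphoryl)-2-methylbut-2-enoate (C5 phosphonate)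
Conditions: P(OEt)3, neat, 120–140 °C, EtBr distilled off
Reagents that add atoms: triethyl phosphite, CCOP(OCC)OCC
Why: Michaelis–Arbuzov reaction at the primary allylic bromide proceeds by SN2 attack of phosphorus and dealkylation, which keeps the 2E geometry.

Step 8
Reactants: 12 ethyl (2E)-4-(diethoxyphosphoryl)-2-methylbut-2-enoate; 13 C10 dialdehyde ((2E,4E,6E)-2,7-dimethylocta-2,4,6-trienedial)
Product: 15 ethyl (2E,4E,6E,8E,10E)-2,6,11-trimethyl-12-oxododeca-2,4,6,8,10-pentaenoate (C15 aldehyde ester), via sodium phosphonate carbanion 14 (not isolated)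
Conditions: NaH, THF, 0 °C; then added slowly to 13 (2 equiv), THF, −20 → 23 °C, dark; excess 13 recovered
Reagents that add atoms: none
Why: Horner–Wadsworth–Emmons olefination at the carbon next to phosphorus of the vinylogous anion gives the E alkene (C11'=C12'), and a single condensation should dominate because the mono-adduct is a longer, less electrophilic polyenal than 13 and 13 is in excess.

Step 9
Reactants: 15 ethyl (2E,4E,6E,8E,10E)-2,6,11-trimethyl-12-oxododeca-2,4,6,8,10-pentaenoate
Product: 16 ethyl (2E,4E,6E,8E,10E,12E)-13-iodo-2,6,11-trimethyltrideca-2,4,6,8,10,12-hexaenoate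
Conditions: CHI3, CrCl2, THF (or dioxane–THF), 0 → 23 °C, dark
Reagents that add atoms: iodoform, IC(I)I
Why: Takai iodoolefination, in which the geminal dichromium carbenoid from CHI3 and CrCl2 adds to the aldehyde and eliminates to the (E)-iodoalkene (C11=C12), is selective for aldehydes and leaves the conjugated ester alone.

Step 10
Reactants: 16 ethyl (2E,4E,6E,8E,10E,12E)-13-iodo-2,6,11-trimethyltrideca-2,4,6,8,10,12-hexaenoate
Product: 17 (2E,4E,6E,8E,10E,12E)-13-iodo-2,6,11-trimethyltrideca-2,4,6,8,10,12-hexaen-1-ol
Conditions: i-Bu2AlH, CH2Cl2, −78 °C; aq. potassium sodium tartrate; dark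
Reagents that add atoms: none
Why: i-Bu2AlH reduces the conjugated ester 1,2 to the allylic alcohol at low temperature and does not touch alkenyl iodides or the polyene.

Step 11
Reactants: 17 (2E,4E,6E,8E,10E,12E)-13-iodo-2,6,11-trimethyltrideca-2,4,6,8,10,12-hexaen-1-ol
Product: 18 tert-butyl{[(2E,4E,6E,8E,10E,12E)-13-iodo-2,6,11-trimethyltrideca-2,4,6,8,10,12-hexaen-1-yl]oxy}dimethylsilane (C16 iodohexaene silyl ether)
Conditions: TBSCl, imidazole, CH2Cl2, 0 → 23 °C, dark
Reagents that add atoms: tert-butyldimethylsilyl chloride, CC(C)(C)[Si](C)(C)Cl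
Why: Standard silylation of a primary allylic alcohol removes the only protic site, so the partner cannot quench the alkenylmetal of step 12, and it uses the same silyl group as the ring so that one later operation frees both hydroxyls.

Step 12
Reactants: 9 {[(1R)-4-(buta-1,3-diyn-1-yl)-3,5,5-trimethylcyclohex-3-en-1-yl]oxy}(tert-butyl)dimethylsilane; 18 C16 iodohexaene silyl ether
Product: 20 bis(tert-butyldimethylsilyl) ether of (3R)-7,8-didehydro-8'-apo-β-carotene-3,8'-diol, via (E)-alkenyldimethylalane 19 (not isolated)
Conditions: 9, Me3Al, Cp2ZrCl2 (cat.), ClCH2CH2Cl, 0 → 23 °C; excess Me3Al and solvent removed in vacuo; then 18, ZnCl2 (cocatalyst), Pd2(dba)3 / P(2-furyl)3 (cat.), THF–DMF, 23 °C, dark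
Reagents that add atoms: trimethylaluminium, C[Al](C)C
Why: Me3Al and Cp2ZrCl2 form a methylzirconium–aluminium species that adds CH3 and metal to the same face of the terminal C9≡C10 bond through a four-centre transition state, methyl to the internal C9 and aluminium to the terminal C10, giving the (E)-alkenylalane 19; ZnCl2 then relays the alkenyl group to palladium, which has inserted into the C11–I bond of 18 with retention, and reductive elimination forms C10–C11. The closest known reaction type is the zirconium-catalysed carboalumination of terminal conjugated enynes and diynes followed by palladium/zinc-cocatalysed Negishi coupling with alkenyl halides, used to assemble all-E polyenes. No ring is closed and no stereocentre is created; C3 is a spectator. The 9E geometry follows from syn addition plus retention in transmetalation and coupling, so C8 and C11 end up trans under kinetic control, and 11E is carried over from the iodide. The step needs chemo- and regioselectivity for the terminal alkyne: C7≡C8 is internal and screened by the C1 gem-dimethyl and C5 methyl groups, and the metal goes to the unsubstituted terminus. Silyl protection of both hydroxyls removes protic sites, and stripping excess Me3Al before the coupling protects the iodohexaene.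

Step 13
Reactants: 20 bis(tert-butyldimethylsilyl) ether of (3R)-7,8-didehydro-8'-apo-β-carotene-3,8'-diol
Product: 21 (3R)-7,8-didehydro-8'-apo-β-carotene-3,8'-diol
Conditions: TBAF, THF, 0 → 23 °C, dark
Reagents that add atoms: none
Why: Fluoride cleaves both Si–O bonds (primary allylic and secondary ring ether) in one operation, and doing this before the oxidation keeps the base-sensitive polyenal away from fluoride.

Step 14
Reactants: 21 (3R)-7,8-didehydro-8'-apo-β-carotene-3,8'-diol
Product: 22 (3R)-3-hydroxy-7,8-didehydro-8'-apo-β-caroten-8'-al (target)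
Conditions: activated MnO2, CH2Cl2, 23 °C, dark
Reagents that add atoms: none
Why: MnO2 oxidises only allylic, here polyene-conjugated, alcohols, so the primary C8' alcohol should go to the aldehyde without over-oxidation while the homoallylic secondary C3 carbinol is left unchanged (chemoselective allylic oxidation).

Compound list
1 | ketoisophorone (2,6,6-trimethylcyclohex-2-ene-1,4-dione) | CC1=CC(=O)CC(C)(C)C1=O | starting material
2 | (6R)-levodione ((6R)-2,2,6-trimethylcyclohexane-1,4-dione) | C[C@@H]1CC(=O)CC(C)(C)C1=O | intermediate (not isolated)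
3 | (4R,6R)-4-hydroxy-2,2,6-trimethylcyclohexan-1-one (actinol) | C[C@@H]1C[C@@H](O)CC(C)(C)C1=O | intermediate
4 | (4R,6R)-4-[(tert-butyldimethylsilyl)oxy]-2,2,6-trimethylcyclohexan-1-one | C[C@@H]1C[C@@H](O[Si](C)(C)C(C)(C)C)CC(C)(C)C1=O | intermediate
5 | 1,4-bis(trimethylsilyl)buta-1,3-diyne | C[Si](C)(C)C#CC#C[Si](C)(C)C | starting material
6 | lithium 4-(trimethylsilyl)buta-1,3-diyn-1-ide | [Li]C#CC#C[Si](C)(C)C | intermediate (not isolated)
7 | (4R,6R)-4-[(tert-butyldimethylsilyl)oxy]-2,2,6-trimethyl-1-[4-(trimethylsilyl)buta-1,3-diyn-1-yl]cyclohexan-1-ol, C1 epimers | C[C@@H]1C[C@@H](O[Si](C)(C)C(C)(C)C)CC(C)(C)C1(O)C#CC#C[Si](C)(C)C | intermediate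
8 | tert-butyldimethyl{[(1R)-3,5,5-trimethyl-4-[4-(trimethylsilyl)buta-1,3-diyn-1-yl]cyclohex-3-en-1-yl]oxy}silane | CC1=C(C#CC#C[Si](C)(C)C)C(C)(C)C[C@H](O[Si](C)(C)C(C)(C)C)C1 | intermediate
9 | {[(1R)-4-(buta-1,3-diyn-1-yl)-3,5,5-trimethylcyclohex-3-en-1-yl]oxy}(tert-butyl)dimethylsilane | CC1=C(C#CC#C)C(C)(C)C[C@H](O[Si](C)(C)C(C)(C)C)C1 | intermediate
10 | ethyl tiglate (ethyl (2E)-2-methylbut-2-enoate) | C/C=C(\C)C(=O)OCC | starting material
11 | ethyl (2E)-4-bromo-2-methylbut-2-enoate | CCOC(=O)/C(C)=C/CBr | intermediate
12 | ethyl (2E)-4-(diethoxyphosphoryl)-2-methylbut-2-enoate | CCOC(=O)/C(C)=C/CP(=O)(OCC)OCC | intermediate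
13 | (2E,4E,6E)-2,7-dimethylocta-2,4,6-trienedial (C10 dialdehyde) | O=C/C(C)=C/C=C/C=C(C)/C=O | starting material
14 | sodium salt of the carbanion of 12 | [Na+].CCOC(=O)/C(C)=C/[CH-]P(=O)(OCC)OCC | intermediate (not isolated)
15 | ethyl (2E,4E,6E,8E,10E)-2,6,11-trimethyl-12-oxododeca-2,4,6,8,10-pentaenoate | O=C/C(C)=C/C=C/C=C(C)/C=C/C=C(\C)C(=O)OCC | intermediate
16 | ethyl (2E,4E,6E,8E,10E,12E)-13-iodo-2,6,11-trimethyltrideca-2,4,6,8,10,12-hexaenoate | I/C=C/C(C)=C/C=C/C=C(C)/C=C/C=C(\C)C(=O)OCC | intermediate
17 | (2E,4E,6E,8E,10E,12E)-13-iodo-2,6,11-trimethyltrideca-2,4,6,8,10,12-hexaen-1-ol | I/C=C/C(C)=C/C=C/C=C(C)/C=C/C=C(\C)CO | intermediate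
18 | tert-butyl{[(2E,4E,6E,8E,10E,12E)-13-iodo-2,6,11-trimethyltrideca-2,4,6,8,10,12-hexaen-1-yl]oxy}dimethylsilane | I/C=C/C(C)=C/C=C/C=C(C)/C=C/C=C(\C)CO[Si](C)(C)C(C)(C)C | intermediate
19 | (E)-alkenyldimethylalane from 9 (methyl on C9, AlMe2 on C10) | CC1=C(C#C/C(C)=C/[Al](C)C)C(C)(C)C[C@H](O[Si](C)(C)C(C)(C)C)C1 | intermediate (not isolated)
20 | bis(tert-butyldimethylsilyl) ether of (3R)-7,8-didehydro-8'-apo-β-carotene-3,8'-diol | CC1=C(C#C/C(C)=C/C=C/C(C)=C/C=C/C=C(C)/C=C/C=C(\C)CO[Si](C)(C)C(C)(C)C)C(C)(C)C[C@H](O[Si](C)(C)C(C)(C)C)C1 | intermediate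
21 | (2E,4E,6E,8E,10E,12E,14E)-17-[(4R)-4-hydroxy-2,6,6-trimethylcyclohex-1-en-1-yl]-2,6,11,15-tetramethylheptadeca-2,4,6,8,10,12,14-heptaen-16-yn-1-ol | CC1=C(C#C/C(C)=C/C=C/C(C)=C/C=C/C=C(C)/C=C/C=C(\C)CO)C(C)(C)C[C@H](O)C1 | intermediate
22 | (2E,4E,6E,8E,10E,12E,14E)-17-[(4R)-4-hydroxy-2,6,6-trimethylcyclohex-1-en-1-yl]-2,6,11,15-tetramethylheptadeca-2,4,6,8,10,12,14-heptaen-16-ynal | CC1=C(C#C/C(C)=C/C=C/C(C)=C/C=C/C=C(C)/C=C/C=C(\C)C=O)C(C)(C)C[C@H](O)C1 | target

Total step count: 14 steps.
Longest linear sequence: 9 steps (steps 6 to 14, from ethyl tiglate); the ring arm is 8 steps (steps 1 to 5 and 12 to 14).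

Steps most likely to fail

Step 12. The diyne may be lost by alumination of its acidic C–H or by oligomerisation. The hand-over from aluminium through zinc to palladium may also stall while the Lewis-acidic metal halides ionise the allylic silyl ether or let the iodohexaene drift in geometry. The fallback sets out from 9 and comes back at 20. After methylalumination of 9 to alane 19 the mixture is treated with I2 (THF, −30 → 0 °C), and the (E)-iodoenyne F1 is isolated and its geometry checked. Lithium–iodine exchange (t-BuLi, Et2O, −78 °C) and trapping with i-PrOBpin should give the alkenyl pinacol boronate F2. Suzuki–Miyaura coupling of F2 with 18 (Pd(PPh3)4, aq. KOH, THF, 23 °C, dark) then forms the same C10–C11 bond with retention at both partners, in the absence of aluminium, zirconium and zinc halides.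

Step 4. The hindered propargylic dichlorophosphate may ionise and be captured by chloride (propargyl or allenyl chloride formation) or rearrange to an enone instead of eliminating, and the diyne may not survive prolonged heating. The fallback sets out from 4 and comes back at 8, replacing steps 3 and 4. Ketone 4 is enolised at its only α-CH (KN(SiMe3)2 or LiN(i-Pr)2, THF, −78 °C) and trapped with PhNTf2 to give the enol triflate F3. Diyne 5 is monodesilylated with MeLi·LiBr and protonated to give 1-(trimethylsilyl)buta-1,3-diyne F4, kept in solution. Sonogashira coupling of F3 with F4 (Pd(PPh3)4, CuI, i-Pr2NH, DMF, 23 °C) should give 8 directly, with the ring alkene already in place and no carbinol to dehydrate.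

Step 9. E selectivity at the new C11=C12 bond may be incomplete, and the light-sensitive iodohexaene ester may scramble or decompose during the chromium work-up. The fallback sets out from 15 and comes back at 16. Colvin homologation of the aldehyde with Me3SiC(Li)N2 (THF, −78 → 0 °C) should give the terminal enyne ester F5. Hydrozirconation of its alkyne with Cp2Zr(H)Cl (THF, 23 °C, dark, slight excess only, so that the conjugated ester is not reduced) and iodinolysis (I2, 0 °C) then delivers 16, with the E geometry fixed by syn addition of Zr–H and retention in the iodination.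

Further compounds
F1 | step 12 | tert-butyl{[(1R)-4-[(3E)-4-iodo-3-methylbut-3-en-1-yn-1-yl]-3,5,5-trimethylcyclohex-3-en-1-yl]oxy}dimethylsilane | CC1=C(C#C/C(C)=C/I)C(C)(C)C[C@H](O[Si](C)(C)C(C)(C)C)C1
F2 | step 12 | tert-butyldimethyl{[(1R)-3,5,5-trimethyl-4-[(3E)-3-methyl-4-(4,4,5,5-tetramethyl-1,3,2-dioxaborolan-2-yl)but-3-en-1-yn-1-yl]cyclohex-3-en-1-yl]oxy}silane | CC1=C(C#C/C(C)=C/B2OC(C)(C)C(C)(C)O2)C(C)(C)C[C@H](O[Si](C)(C)C(C)(C)C)C1
F3 | step 4 | (4R)-4-[(tert-butyldimethylsilyl)oxy]-2,6,6-trimethylcyclohex-1-en-1-yl trifluoromethanesulfonate | CC1=C(OS(=O)(=O)C(F)(F)F)C(C)(C)C[C@H](O[Si](C)(C)C(C)(C)C)C1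
F4 | step 4 | 1-(trimethylsilyl)buta-1,3-diyne | C[Si](C)(C)C#CC#C
F5 | step 9 | ethyl (2E,4E,6E,8E,10E)-2,6,11-trimethyltrideca-2,4,6,8,10-pentaen-12-ynoate | C#C/C(C)=C/C=C/C=C(C)/C=C/C=C(\C)C(=O)OCC
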